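The polyene is cut at the C10–C11 single bond (carotenoid numbering; ring A is the hydroxylated cyclohexene C1–C6, ring B the cyclohexene bearing the C6' stereocentre). The key step exploits the enyne C7≡C8–C9(CH3)=C10 beside ring A: its methyl-branched alkene is the syn-methylmetalation product of a C9≡C10 triple bond. A ring-A terminal 1,3-diyne (C13, no C9 methyl) is methylaluminated under Cp2ZrCl2 catalysis and the resulting (E)-alkenylalane is coupled in the same flask, with ZnCl2 and a zerovalent palladium catalyst, to a C26 (E)-heptaenyl iodide made from (R)-α-ionone. One operation installs the C9 methyl, fixes the 9E geometry and forms C10–C11.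

Key step: step 9

Assumption: (R)-α-ionone (1) and (4R,6R)-4-hydroxy-2,2,6-trimethylcyclohexanone (8) are bought as single enantiomers; they supply C6' and C3, the only stereocentres of the target.

Step 1
Reactants: 1 (R)-α-ionone
Product: 2 (R)-vinyl-α-ionol (both carbinol epimers)
Conditions: CH2=CHMgBr, THF, −20 → 0 °C; then H2O/NH4Cl
Reagents that add atoms: vinylmagnesium bromide, C=C[Mg]Br
Why: Grignard 1,2-addition to the enone carbonyl at low temperature should outrun deprotonation at the hindered C6' position, and the new carbinol centre, formed as a mixture, is erased in step 2.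

Step 2
Reactants: 2 (R)-vinyl-α-ionol
Product: 3 C15 (2E,4E)-dienyl triphenylphosphonium bromide
Conditions: PPh3·HBr, MeOH, rt
Reagents that add atoms: triphenylphosphine hydrobromide, Br.c1ccc(cc1)P(c1ccccc1)c1ccccc1
Why: Ionisation of the tertiary allylic alcohol and capture of the delocalised cation by PPh3 at the unhindered primary terminus (SN1' allylic transposition) should give the phosphonium salt with a mainly E trisubstituted C9'=C10' bond, the mild acid leaving the ring-B alkene and C6' untouched.

Step 3
Reactants: 3 C15 phosphonium bromide; 4 (2E,4E,6E)-2,7-dimethylocta-2,4,6-trienedial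
Product: 6 all-E C25 hexaenal (6'R), via phosphorus ylide 5 (not isolated)
Conditions: NaOMe, MeOH/CH2Cl2, 0 °C → rt, 4 in excess; then heptane, 80 °C (Z → E equilibration), dark
Reagents that add atoms: none
Why: Wittig olefination of one aldehyde of the symmetrical dialdehyde used in excess should stop at the mono-adduct, because the remaining formyl group of 6 is deactivated by the longer conjugation, and the disubstituted C11'=C12' bond is equilibrated thermally to E.

Step 4
Reactants: 6 C25 hexaenal
Product: 7 C26 (E)-heptaenyl iodide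
Conditions: CrCl2, CHI3, THF/1,4-dioxane, 0 °C → rt, dark
Reagents that add atoms: iodoform, C(I)(I)I
Why: Takai iodoolefination, in which the geminal dichromium species from CHI3 adds to the only carbonyl group and eliminates to the (E)-iodoalkene, should add C11 with the 11E geometry.

Step 5
Reactants: 8 (4R,6R)-4-hydroxy-2,2,6-trimethylcyclohexanone
Product: 9 TBS ether of 8
Conditions: TBSCl, imidazole, DMF, rt
Reagents that add atoms: tert-butyldimethylsilyl chloride, CC(C)(C)[Si](C)(C)Cl
Why: Standard silylation of the secondary alcohol masks the only acidic O–H before enolate formation.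

Step 6
Reactants: 9 silyloxy ketone
Product: 11 (R)-enol triflate, via lithium enolate 10 (not isolated)
Conditions: LiN(iPr)2, THF, −78 → 0 °C; PhNTf2, −78 °C → rt
Reagents that add atoms: N-phenylbis(trifluoromethanesulfonimide), O=S(=O)(N(c1ccccc1)S(=O)(=O)C(F)(F)F)C(F)(F)F
Why: The ketone has a single enolisable position (the other α-carbon is quaternary), so enolate O-triflation should give only the tetrasubstituted enol triflate, erasing the methyl-bearing centre on purpose while the carbinol centre, γ to the carbonyl, cannot eliminate.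

Step 7
Reactants: 12 1,4-bis(trimethylsilyl)buta-1,3-diyne; 11 enol triflate
Product: 15 ring-A silyl-capped diyne, via lithium diynide 13 (not isolated), via diynylzinc bromide 14 (not isolated)
Conditions: 12, MeLi·LiBr (1.0 equiv), THF, rt; ZnBr2, 0 °C; then 11, Pd(PPh3)4 (5 mol %), THF, 50 °C
Reagents that add atoms: none
Why: Mono-desilylation of 12 by MeLi gives the lithium diynide, and Negishi alkynylation of the enol triflate by its zinc derivative should form the C6–C7 bond without diyne homocoupling.

Step 8
Reactants: 15 silyl-capped diyne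
Product: 16 ring-A terminal 1,3-diyne
Conditions: K2CO3 (cat.), MeOH/THF, 0 °C; solution used at once
Reagents that add atoms: none
Why: Base-catalysed methanolysis cleaves the alkynyl C–Si bond selectively, since the secondary TBS ether is stable to K2CO3/MeOH.

Step 9
Reactants: 16 ring-A terminal 1,3-diyne; 7 C26 (E)-heptaenyl iodide
Product: 19 O-TBS ether of the target, via alkenylalane 17 (not isolated), via alkenylzinc chloride 18 (not isolated)
Conditions: 16 (1.3 equiv), AlMe3 (2.5 equiv), Cp2ZrCl2 (0.3 equiv), CH2Cl2, 0 → 23 °C; volatiles removed in vacuo; then ZnCl2 (1.3 equiv), 7, Pd2(dba)3 (2.5 mol %), tri(2-furyl)phosphine (10 mol %), THF/DMF, 23 °C, dark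
Reagents that add atoms: trimethylaluminium, C[Al](C)C
Why: AlMe3 activated by Cp2ZrCl2 adds methyl and aluminium syn across the terminal C9≡C10 bond of 16, methyl to the internal carbon C9 and aluminium to the terminal carbon C10 (zirconium-catalysed carboalumination), giving the (E)-alkenylalane 17; transmetalation to zinc (18) and a zerovalent palladium cycle (oxidative addition into the C–I bond of 7, transmetalation, reductive elimination; Negishi coupling) then forge the C10–C11 sp2–sp2 bond with retention of both alkene geometries. The closest known reaction type is the one-pot methylalumination/palladium–zinc cross-coupling of conjugated terminal alkynes with alkenyl halides, which builds exactly the C(CH3)=CH–CH=CH motif of isoprenoid polyenes. No ring is closed and no stereocentre is created; the 9E geometry follows from the syn addition and the 11E geometry is carried in from 7. The step needs site selectivity between the two triple bonds and regioselectivity of methyl delivery: the internal C7≡C8 bond is disubstituted and shielded by the C1 gem-dimethyl and C5 methyl groups of ring A, while the terminal alkyne is unhindered and polarised to place aluminium at C10. Kinetic, stereospecific assembly is chosen because 7,8-didehydro polyenes are prone to drift from 9E to 9Z under equilibrating conditions. The silyl ether, the tetrasubstituted ring-A alkene and the ring-B alkene should be inert, and removal of excess AlMe3 before the coupling should limit methyl transfer to 7.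

Step 10
Reactants: 19 O-TBS ether of the target
Product: 20 (3R,6'R)-7,8-didehydro-β,ε-caroten-3-ol (all-E, target)
Conditions: Bu4NF, AcOH, THF, 0 °C → rt, dark, argon
Reagents that add atoms: none
Why: Buffered fluoride cleavage of the secondary silyl ether should leave the polyene, the triple bond and both stereocentres untouched.

Compound list
1 | (R)-α-ionone, (3E)-4-[(1R)-2,6,6-trimethylcyclohex-2-en-1-yl]but-3-en-2-one | CC1=CCCC(C)(C)[C@H]1/C=C/C(C)=O | starting material
2 | (1E)-3-methyl-1-[(1R)-2,6,6-trimethylcyclohex-2-en-1-yl]penta-1,4-dien-3-ol (both C3 epimers) | CC1=CCCC(C)(C)[C@H]1/C=C/C(C)(O)C=C | intermediate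
3 | [(2E,4E)-3-methyl-5-[(1R)-2,6,6-trimethylcyclohex-2-en-1-yl]penta-2,4-dien-1-yl]triphenylphosphonium bromide | CC1=CCCC(C)(C)[C@H]1/C=C/C(C)=C/C[P+](c1ccccc1)(c1ccccc1)c1ccccc1.[Br-] | intermediate
4 | (2E,4E,6E)-2,7-dimethylocta-2,4,6-trienedial | O=C/C(C)=C/C=C/C=C(C)/C=O | starting material
5 | phosphorus ylide of 3, (2E,4E)-3-methyl-5-[(1R)-2,6,6-trimethylcyclohex-2-en-1-yl]penta-2,4-dien-1-ylidene(triphenyl)phosphorane | CC1=CCCC(C)(C)[C@H]1/C=C/C(C)=C/C=P(c1ccccc1)(c1ccccc1)c1ccccc1 | intermediate
6 | (2E,4E,6E,8E,10E,12E)-2,7,11-trimethyl-13-[(1R)-2,6,6-trimethylcyclohex-2-en-1-yl]trideca-2,4,6,8,10,12-hexaenal | CC1=CCCC(C)(C)[C@H]1/C=C/C(C)=C/C=C/C(C)=C/C=C/C=C(C)/C=O | intermediate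
7 | (6R)-6-[(1E,3E,5E,7E,9E,11E,13E)-14-iodo-3,7,12-trimethyltetradeca-1,3,5,7,9,11,13-heptaen-1-yl]-1,5,5-trimethylcyclohex-1-ene | CC1=CCCC(C)(C)[C@H]1/C=C/C(C)=C/C=C/C(C)=C/C=C/C=C(C)/C=C/I | intermediate
8 | (4R,6R)-4-hydroxy-2,2,6-trimethylcyclohexan-1-one | O=C1[C@H](C)C[C@@H](O)CC1(C)C | starting material
9 | (4R,6R)-4-[(tert-butyldimethylsilyl)oxy]-2,2,6-trimethylcyclohexan-1-one | O=C1[C@H](C)C[C@@H](O[Si](C)(C)C(C)(C)C)CC1(C)C | intermediate
10 | lithium (4R)-4-[(tert-butyldimethylsilyl)oxy]-2,6,6-trimethylcyclohex-1-en-1-olate | [Li]OC1=C(C)C[C@@H](O[Si](C)(C)C(C)(C)C)CC1(C)C | intermediate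
11 | (4R)-4-[(tert-butyldimethylsilyl)oxy]-2,6,6-trimethylcyclohex-1-en-1-yl trifluoromethanesulfonate | O=S(=O)(OC1=C(C)C[C@@H](O[Si](C)(C)C(C)(C)C)CC1(C)C)C(F)(F)F | intermediate
12 | 1,4-bis(trimethylsilyl)buta-1,3-diyne | C[Si](C)(C)C#CC#C[Si](C)(C)C | starting material
13 | lithium 4-(trimethylsilyl)buta-1,3-diyn-1-ide | [Li]C#CC#C[Si](C)(C)C | intermediate
14 | bromo[4-(trimethylsilyl)buta-1,3-diyn-1-yl]zinc | Br[Zn]C#CC#C[Si](C)(C)C | intermediate
15 | tert-butyldimethyl{[(1R)-3,5,5-trimethyl-4-[4-(trimethylsilyl)buta-1,3-diyn-1-yl]cyclohex-3-en-1-yl]oxy}silane | C[Si](C)(C)C#CC#CC1=C(C)C[C@@H](O[Si](C)(C)C(C)(C)C)CC1(C)C | intermediate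
16 | {[(1R)-4-(buta-1,3-diyn-1-yl)-3,5,5-trimethylcyclohex-3-en-1-yl]oxy}(tert-butyl)dimethylsilane | C#CC#CC1=C(C)C[C@@H](O[Si](C)(C)C(C)(C)C)CC1(C)C | intermediate
17 | dimethyl[(1E)-2-methyl-4-[(4R)-4-[(tert-butyldimethylsilyl)oxy]-2,6,6-trimethylcyclohex-1-en-1-yl]but-1-en-3-yn-1-yl]alane | C[Al](C)/C=C(\C)C#CC1=C(C)C[C@@H](O[Si](C)(C)C(C)(C)C)CC1(C)C | intermediate
18 | chloro[(1E)-2-methyl-4-[(4R)-4-[(tert-butyldimethylsilyl)oxy]-2,6,6-trimethylcyclohex-1-en-1-yl]but-1-en-3-yn-1-yl]zinc | Cl[Zn]/C=C(\C)C#CC1=C(C)C[C@@H](O[Si](C)(C)C(C)(C)C)CC1(C)C | intermediate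
19 | (3R,6'R)-3-[(tert-butyldimethylsilyl)oxy]-7,8-didehydro-β,ε-carotene (all-E) | CC1=CCCC(C)(C)[C@H]1/C=C/C(C)=C/C=C/C(C)=C/C=C/C=C(C)/C=C/C=C(\C)C#CC1=C(C)C[C@@H](O[Si](C)(C)C(C)(C)C)CC1(C)C | intermediate
20 | (3R,6'R)-7,8-didehydro-β,ε-caroten-3-ol (all-E) | CC1=CCCC(C)(C)[C@H]1/C=C/C(C)=C/C=C/C(C)=C/C=C/C=C(C)/C=C/C=C(\C)C#CC1=C(C)C[C@@H](O)CC1(C)C | target

Total step count: 10. Longest linear sequence: 6 steps (steps 1–4, 9, 10, or equally steps 5–8, 9, 10).

Steps most likely to fail

Step 9. The acidic diyne C–H may be deprotonated by AlMe3 in competition with carbometalation. Methyl delivery may be incompletely regioselective, and the heptaenyl iodide may decay in the presence of aluminium and zirconium residues, so that the one-pot union erodes in conversion and geometric purity. The fallback separates carbometalation from coupling and reverses the polarity of the long fragment. It sets out from 16 (with aldehyde 6 as the second partner) and comes back at 19. Diyne 16 is methylaluminated as before to alane 17, which is quenched with I2 in THF at −30 °C to give the isolable, purifiable (E)-iodoenyne F1. Aldehyde 6 is converted by Takai-type chromium-mediated stannylolefination (Bu3SnCHBr2, CrCl2, LiI, THF/DMF) into the (E)-heptaenylstannane F2. A Stille coupling of F1 and F2 (Pd2(dba)3, AsPh3, DMF, rt, dark) should then form the same C10–C11 bond and deliver 19, without the iodide 7.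

Step 4. Reductive side reactions of the extended polyenal with CrCl2 and incomplete E-selectivity of the iodoolefination may lower the supply and purity of 7. The fallback builds the iodovinyl terminus by homologation and hydrometalation instead; it sets out from 6 and comes back at 7. Aldehyde 6 is homologated with lithiated trimethylsilyldiazomethane (Me3SiCHN2, LiN(iPr)2, THF, −78 °C → rt; Colvin rearrangement) to the terminal hexaenyne F3. Syn-hydrozirconation with Cp2Zr(H)Cl in THF gives the alkenylzirconocene chloride F4 (not isolated), and iodinolysis with I2 at 0 °C should give 7 with the E geometry fixed by the syn addition.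

Step 7. Oxidative addition into the hindered tetrasubstituted enol triflate may be slow, so that the diynylzinc reagent decomposes before it couples. The fallback forms the C6–C7 bond by carbonyl addition instead; it sets out from 9 and comes back at 15. Lithium diynide 13, made as in step 7, is added to ketone 9 (THF, −78 → 0 °C) to give the tertiary propargylic alcohol F5 as a mixture of carbinol epimers. Dehydration with POCl3 in pyridine at 80 °C can only run toward the methyl-bearing ring carbon, because the other neighbour is quaternary, and should give 15.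

Further compounds
F1 | step 9 | tert-butyl{[(1R)-4-[(3E)-4-iodo-3-methylbut-3-en-1-yn-1-yl]-3,5,5-trimethylcyclohex-3-en-1-yl]oxy}dimethylsilane | I/C=C(\C)C#CC1=C(C)C[C@@H](O[Si](C)(C)C(C)(C)C)CC1(C)C
F2 | step 9 | tributyl[(1E,3E,5E,7E,9E,11E,13E)-3,8,12-trimethyl-14-[(1R)-2,6,6-trimethylcyclohex-2-en-1-yl]tetradeca-1,3,5,7,9,11,13-heptaen-1-yl]stannane | CC1=CCCC(C)(C)[C@H]1/C=C/C(C)=C/C=C/C(C)=C/C=C/C=C(C)/C=C/[Sn](CCCC)(CCCC)CCCC
F3 | step 4 | (6R)-1,5,5-trimethyl-6-[(1E,3E,5E,7E,9E,11E)-3,7,12-trimethyltetradeca-1,3,5,7,9,11-hexaen-13-yn-1-yl]cyclohex-1-ene | CC1=CCCC(C)(C)[C@H]1/C=C/C(C)=C/C=C/C(C)=C/C=C/C=C(C)/C#C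
F4 | step 4 | chlorobis(cyclopentadienyl)[(1E,3E,5E,7E,9E,11E,13E)-3,8,12-trimethyl-14-[(1R)-2,6,6-trimethylcyclohex-2-en-1-yl]tetradeca-1,3,5,7,9,11,13-heptaen-1-yl]zirconium | CC1=CCCC(C)(C)[C@H]1/C=C/C(C)=C/C=C/C(C)=C/C=C/C=C(C)/C=C/[Zr](Cl)(C1C=CC=C1)C1C=CC=C1
F5 | step 7 | (4R,6R)-4-[(tert-butyldimethylsilyl)oxy]-2,2,6-trimethyl-1-[4-(trimethylsilyl)buta-1,3-diyn-1-yl]cyclohexan-1-ol (both C1 epimers) | C[Si](C)(C)C#CC#CC1(O)[C@H](C)C[C@@H](O[Si](C)(C)C(C)(C)C)CC1(C)C
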